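**Retrosynthetic overview**

1. The target is a 3-hydroxyisoflavanone. The strategy rests on C3 of ring C, a fully substituted carbinol carbon bonded to C1' of ring B, the C4 carbonyl, a hydroxyl oxygen and the C2 oxymethylene: the hydroxyl and C2 can both be added in one step to a carbene at C3 that has ring B as donor and the C4 carbonyl as acceptor.
2. Ring C is opened at O1–C2 (Mitsunobu closure of a ring A ortho phenol onto the primary carbinol after desilylation). It is the only ring formed in the route and it closes last.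
3. The C3–OH and C2–C3 bonds are cut together: diazo ketone, water and formaldehyde under Rh2(OAc)4 and a chiral phosphoric acid, which sets C3.
4. The diazo ketone comes from the deoxybenzoin by diazo transfer. The deoxybenzoin comes from palladium-catalysed α-arylation of silylated 2',4',6'-trihydroxyacetophenone with the ring B bromide.
5. The ring B bromide comes from 4-bromo-3-methoxyphenol by O-prenylation, Claisen rearrangement (1,1-dimethylallyl group at C5') and silylation.

Key step: step 7

**Assumptions (remarks on the chemistry)**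

- The sense of induction of the phosphoric acid cannot be predicted with confidence for this substrate. The enantiomer of the acid is chosen in the first runs so that the (R)-diol is formed.
- Isoflavanone numbering is used: ring C is O1, C2, C3, C4; ring A is C4a to C8a; ring B is C1' to C6'.
- The ring A aryl ketone is bought in 7 and not made by acid-mediated acylation, because HCl or Lewis acids would add to or cyclise the 1,1-dimethylallyl group.

**Route**

Step 1
Reactants: 1 4-bromo-3-methoxyphenol; 2 prenyl bromide (1-bromo-3-methylbut-2-ene)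
Product: 3 1-bromo-2-methoxy-4-[(3-methylbut-2-en-1-yl)oxy]benzene
Conditions: K2CO3, acetone, reflux
Reagents that add atoms: none
Why: Williamson ether synthesis, in which the phenoxide formed with K2CO3 displaces bromide from the primary allylic carbon of 2 in an SN2 reaction at oxygen.

Step 2
Reactants: 3 1-bromo-2-methoxy-4-[(3-methylbut-2-en-1-yl)oxy]benzene
Product: 5 4-bromo-5-methoxy-2-(2-methylbut-3-en-2-yl)phenol, via dienone 4 (not isolated)
Conditions: PhNEt2, 190 °C, sealed tube
Reagents that add atoms: none
Why: Aromatic Claisen rearrangement, in which the [3,3] shift carries the tertiary terminus of the prenyl group to the ortho carbon para to the methoxy group (the para position is blocked by bromine and the other ortho carbon is flanked by two oxygens) and dienone 4 tautomerises to the phenol.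

Step 3
Reactants: 5 4-bromo-5-methoxy-2-(2-methylbut-3-en-2-yl)phenol
Product: 6 1-bromo-2-methoxy-5-(2-methylbut-3-en-2-yl)-4-(triisopropylsilyloxy)benzene
Conditions: TIPSOTf, 2,6-lutidine, CH2Cl2, 0 °C to rt
Reagents that add atoms: triisopropylsilyl trifluoromethanesulfonate (TIPSOTf), CC(C)[Si](OS(=O)(=O)C(F)(F)F)(C(C)C)C(C)C
Why: O-Silylation of a hindered phenol with a silyl triflate, which is reactive enough to reach the oxygen beside the tertiary alkyl group, while 2,6-lutidine buffers the triflic acid so that the vinyl group is not protonated.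

Step 4
Reactants: 7 1-(2,4,6-trihydroxyphenyl)ethanone (2',4',6'-trihydroxyacetophenone, dried)
Product: 8 1-[2,4,6-tris(triisopropylsilyloxy)phenyl]ethanone
Conditions: TIPSOTf (3.3 equiv), 2,6-lutidine, CH2Cl2, 0 °C to rt
Reagents that add atoms: triisopropylsilyl trifluoromethanesulfonate (TIPSOTf), CC(C)[Si](OS(=O)(=O)C(F)(F)F)(C(C)C)C(C)C
Why: Exhaustive O-silylation with a silyl triflate, which should silylate the two hydrogen-bonded ortho phenols and the para phenol, while the weak base 2,6-lutidine should not turn the methyl ketone into its silyl enol ether.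

Step 5
Reactants: 6 1-bromo-2-methoxy-5-(2-methylbut-3-en-2-yl)-4-(triisopropylsilyloxy)benzene; 8 1-[2,4,6-tris(triisopropylsilyloxy)phenyl]ethanone
Product: 9 2-[2-methoxy-5-(2-methylbut-3-en-2-yl)-4-(triisopropylsilyloxy)phenyl]-1-[2,4,6-tris(triisopropylsilyloxy)phenyl]ethanone
Conditions: Pd2(dba)3 (2 mol %), XPhos (8 mol %), K3PO4, toluene, 90 °C
Reagents that add atoms: none
Why: Palladium-catalysed α-arylation of a ketone enolate (Buchwald–Hartwig type), in which zerovalent palladium inserts into the C–Br bond of 6, the enolate of 8 binds through carbon and reductive elimination joins the future C3 to C1' of ring B, the phosphate base being mild towards the aryl silyl ethers and the bulky ligand holding the reaction at monoarylation.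

Step 6
Reactants: 9 2-[2-methoxy-5-(2-methylbut-3-en-2-yl)-4-(triisopropylsilyloxy)phenyl]-1-[2,4,6-tris(triisopropylsilyloxy)phenyl]ethanone
Product: 10 2-diazo-2-[2-methoxy-5-(2-methylbut-3-en-2-yl)-4-(triisopropylsilyloxy)phenyl]-1-[2,4,6-tris(triisopropylsilyloxy)phenyl]ethanone
Conditions: p-ABSA, DBU, dry MeCN, 0 °C to rt
Reagents that add atoms: 4-acetamidobenzenesulfonyl azide (p-ABSA), CC(=O)Nc1ccc(cc1)S(=O)(=O)N=[N+]=[N-]
Why: Regitz diazo transfer, in which DBU deprotonates the methylene group that is both benzylic and α to the ketone, and the enolate adds to the terminal nitrogen of the sulfonyl azide and expels the sulfonamide to leave the diazo group on the future C3.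

Step 7
Reactants: 10 2-diazo-2-[2-methoxy-5-(2-methylbut-3-en-2-yl)-4-(triisopropylsilyloxy)phenyl]-1-[2,4,6-tris(triisopropylsilyloxy)phenyl]ethanone; 11 formaldehyde; 12 water
Product: 14 (2R)-2,3-dihydroxy-2-[2-methoxy-5-(2-methylbut-3-en-2-yl)-4-(triisopropylsilyloxy)phenyl]-1-[2,4,6-tris(triisopropylsilyloxy)phenyl]propan-1-one, via oxonium ylide 13 (not isolated)
Conditions: Rh2(OAc)4 (2 mol %), 3,3'-bis(triphenylsilyl)-1,1'-binaphthyl-2,2'-diyl hydrogen phosphate (10 mol %, whichever enantiomer gives the (R)-diol), monomeric CH2O (methanol-free, from cracked paraformaldehyde, 5 equiv), H2O (3 equiv), CH2Cl2, −10 °C, slow addition of 10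
Reagents that add atoms: none
Why: Proposed new method: dirhodium tetraacetate expels N2 from 10 to give a donor/acceptor rhodium carbene at C3, water adds to it to form oxonium ylide 13 (in effect the enol of the benzoin), and this adds through carbon to formaldehyde held by the chiral phosphoric acid faster than it undergoes the 1,2-proton shift, so that the C3–O and C2–C3 bonds form in one operation. The closest known reaction type is the three-component reaction co-catalysed by a dirhodium carboxylate and a chiral phosphoric acid, in which an oxonium ylide from a diazo carbonyl compound and an alcohol or water is trapped by an imine or an aldehyde; the enantioselective pairing of water and formaldehyde on an acyclic diaryl diazo ketone has not been shown. No ring closes in this step. The C3 stereocentre is set by the phosphate, which is expected to bridge the enol hydroxyl and the formaldehyde oxygen by hydrogen bonds inside the pocket of the two triphenylsilyl groups and so expose one face of the enol. The step needs water to win over the ring A ortho oxygens for the carbene and the aldol addition to win over proton transfer. The bulky, weakly basic triisopropylsilyl ethers and the twist of the 2,6-disubstituted aroyl group disfavour five-membered ylide formation, slow addition keeps the carbene away from the vinyl group, and the small size and high electrophilicity of formaldehyde favour trapping at the congested carbon.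

Step 8
Reactants: 14 (2R)-2,3-dihydroxy-2-[2-methoxy-5-(2-methylbut-3-en-2-yl)-4-(triisopropylsilyloxy)phenyl]-1-[2,4,6-tris(triisopropylsilyloxy)phenyl]propan-1-one
Product: 15 (2R)-2,3-dihydroxy-2-[4-hydroxy-2-methoxy-5-(2-methylbut-3-en-2-yl)phenyl]-1-(2,4,6-trihydroxyphenyl)propan-1-one
Conditions: TBAF (4.4 equiv), AcOH (4.4 equiv), THF, 0 °C to rt
Reagents that add atoms: none
Why: Fluoride-mediated cleavage of aryl silyl ethers, in which fluoride attacks silicon and frees the four phenols while acetic acid keeps the medium near neutral, so that the β-hydroxy ketone should not lose formaldehyde by retro-aldol cleavage and C3 keeps its configuration.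

Step 9
Reactants: 15 (2R)-2,3-dihydroxy-2-[4-hydroxy-2-methoxy-5-(2-methylbut-3-en-2-yl)phenyl]-1-(2,4,6-trihydroxyphenyl)propan-1-one
Product: 16 (3R)-3,5,7-trihydroxy-3-[4-hydroxy-2-methoxy-5-(2-methylbut-3-en-2-yl)phenyl]-2,3-dihydro-4H-chromen-4-one
Conditions: PPh3, DIAD, THF (high dilution), 0 °C to rt
Reagents that add atoms: none
Why: Intramolecular Mitsunobu etherification, in which the primary alcohol is activated as its alkoxyphosphonium salt and displaced by one of the two equivalent ortho phenoxides of ring A in a 6-exo-tet closure that forms the O1–C2 bond of ring C, the tertiary alcohol being too hindered to be activated and C3 not being touched, so that the (R) configuration is carried over.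

**Compound list**

1 | 4-bromo-3-methoxyphenol | COc1cc(O)ccc1Br | starting material
2 | prenyl bromide (1-bromo-3-methylbut-2-ene) | CC(C)=CCBr | starting material
3 | 1-bromo-2-methoxy-4-[(3-methylbut-2-en-1-yl)oxy]benzene | COc1cc(OCC=C(C)C)ccc1Br | intermediate
4 | 4-bromo-3-methoxy-6-(2-methylbut-3-en-2-yl)cyclohexa-2,4-dien-1-one (racemic, not isolated) | O=C1C=C(OC)C(Br)=CC1C(C)(C)C=C | intermediate
5 | 4-bromo-5-methoxy-2-(2-methylbut-3-en-2-yl)phenol | C=CC(C)(C)c1cc(Br)c(OC)cc1O | intermediate
6 | 1-bromo-2-methoxy-5-(2-methylbut-3-en-2-yl)-4-(triisopropylsilyloxy)benzene | C=CC(C)(C)c1cc(Br)c(OC)cc1O[Si](C(C)C)(C(C)C)C(C)C | intermediate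
7 | 1-(2,4,6-trihydroxyphenyl)ethanone | CC(=O)c1c(O)cc(O)cc1O | starting material
8 | 1-[2,4,6-tris(triisopropylsilyloxy)phenyl]ethanone | CC(=O)c1c(O[Si](C(C)C)(C(C)C)C(C)C)cc(O[Si](C(C)C)(C(C)C)C(C)C)cc1O[Si](C(C)C)(C(C)C)C(C)C | intermediate
9 | 2-[2-methoxy-5-(2-methylbut-3-en-2-yl)-4-(triisopropylsilyloxy)phenyl]-1-[2,4,6-tris(triisopropylsilyloxy)phenyl]ethanone | C=CC(C)(C)c1cc(CC(=O)c2c(O[Si](C(C)C)(C(C)C)C(C)C)cc(O[Si](C(C)C)(C(C)C)C(C)C)cc2O[Si](C(C)C)(C(C)C)C(C)C)c(OC)cc1O[Si](C(C)C)(C(C)C)C(C)C | intermediate
10 | 2-diazo-2-[2-methoxy-5-(2-methylbut-3-en-2-yl)-4-(triisopropylsilyloxy)phenyl]-1-[2,4,6-tris(triisopropylsilyloxy)phenyl]ethanone | C=CC(C)(C)c1cc(C(=[N+]=[N-])C(=O)c2c(O[Si](C(C)C)(C(C)C)C(C)C)cc(O[Si](C(C)C)(C(C)C)C(C)C)cc2O[Si](C(C)C)(C(C)C)C(C)C)c(OC)cc1O[Si](C(C)C)(C(C)C)C(C)C | intermediate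
11 | formaldehyde | C=O | starting material
12 | water | O | starting material
13 | oxonium ylide of the carbene from 10 and water, drawn as its enolate form (alkene geometry not defined; neutral tautomer is the ene-diol; not isolated) | C=CC(C)(C)c1cc(C([OH2+])=C([O-])c2c(O[Si](C(C)C)(C(C)C)C(C)C)cc(O[Si](C(C)C)(C(C)C)C(C)C)cc2O[Si](C(C)C)(C(C)C)C(C)C)c(OC)cc1O[Si](C(C)C)(C(C)C)C(C)C | intermediate
14 | (2R)-2,3-dihydroxy-2-[2-methoxy-5-(2-methylbut-3-en-2-yl)-4-(triisopropylsilyloxy)phenyl]-1-[2,4,6-tris(triisopropylsilyloxy)phenyl]propan-1-one | C=CC(C)(C)c1cc([C@@](O)(CO)C(=O)c2c(O[Si](C(C)C)(C(C)C)C(C)C)cc(O[Si](C(C)C)(C(C)C)C(C)C)cc2O[Si](C(C)C)(C(C)C)C(C)C)c(OC)cc1O[Si](C(C)C)(C(C)C)C(C)C | intermediate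
15 | (2R)-2,3-dihydroxy-2-[4-hydroxy-2-methoxy-5-(2-methylbut-3-en-2-yl)phenyl]-1-(2,4,6-trihydroxyphenyl)propan-1-one | C=CC(C)(C)c1cc([C@@](O)(CO)C(=O)c2c(O)cc(O)cc2O)c(OC)cc1O | intermediate
16 | (3R)-3,5,7-trihydroxy-3-[4-hydroxy-2-methoxy-5-(2-methylbut-3-en-2-yl)phenyl]-2,3-dihydro-4H-chromen-4-one | C=CC(C)(C)c1cc([C@@]2(O)COc3cc(O)cc(O)c3C2=O)c(OC)cc1O | target

**Step count**

Total steps: 9. Longest linear sequence: 8 steps (steps 1, 2, 3, 5, 6, 7, 8, 9).

**Steps most likely to fail**

Step 7. The 1,2-proton shift of the ylide may outrun the aldol trapping (plain O–H insertion), the carbene may be captured by an ortho silyloxy oxygen of ring A, or the facial selectivity may be poor. The fallback builds the tertiary carbinol without a carbene; it sets out from 9 and rejoins the route at 16. α-Methylenation of 9 with bis(dimethylamino)methane and Ac2O should give the enone F1. Weitz–Scheffer epoxidation with t-BuOOH and DBU, which attacks only the electron-poor double bond, should give the racemic oxiranyl ketone F2. TBAF in THF would remove the four silyl groups, and an ortho phenoxide of ring A should open the oxirane at its CH2 carbon, as in the ring-closing stage of the Algar–Flynn–Oyamada reaction, to give racemic 16. Chromatography on a chiral stationary phase would then separate 16 from its (3S)-antipode F3.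

Step 5. The ortho silyl groups may migrate to the enolate oxygen or be lost under the basic conditions, the vinyl group may undergo Heck-type arylation, or the electron-rich bromide may fail to couple with the hindered ketone. The fallback forms the same carbon–carbon bond by carbonyl addition; it sets out from 8 and 6 and rejoins the route at 9. Riley oxidation of 8 with SeO2 in aqueous dioxane would give the aryl glyoxal F4, dried by azeotropic removal of water. Bromine–lithium exchange on 6 with t-BuLi in THF at −78 °C would give the aryllithium F5. F5 should add to the aldehyde carbonyl of F4, the ketone being shielded by the two ortho silyloxy groups, to give the racemic benzoin F6. Acetylation (Ac2O, pyridine, DMAP) to the acetate F7 and reductive cleavage of the α-acetoxy group with samarium diiodide in THF/MeOH would give 9.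

Step 9. The 1,2-diol may be diverted into an oxirane, the more acidic para phenol may form ethers between molecules, or oligomers may form. The fallback closes ring C by displacement of a preformed leaving group; it sets out from 14 and rejoins the route at 16 without passing through 15. The primary alcohol of 14 would be sulfonylated selectively with MsCl and Et3N in CH2Cl2 at −20 °C to the monomesylate F8 while the phenols are still silylated. TBAF in THF would then free the phenoxides, and an ortho phenoxide should displace the mesylate in the same flask (intramolecular Williamson closure) to give 16.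

**Further compounds**

F1 | step 7 | 2-[2-methoxy-5-(2-methylbut-3-en-2-yl)-4-(triisopropylsilyloxy)phenyl]-1-[2,4,6-tris(triisopropylsilyloxy)phenyl]prop-2-en-1-one | C=CC(C)(C)c1cc(C(=C)C(=O)c2c(O[Si](C(C)C)(C(C)C)C(C)C)cc(O[Si](C(C)C)(C(C)C)C(C)C)cc2O[Si](C(C)C)(C(C)C)C(C)C)c(OC)cc1O[Si](C(C)C)(C(C)C)C(C)C
F2 | step 7 | {2-[2-methoxy-5-(2-methylbut-3-en-2-yl)-4-(triisopropylsilyloxy)phenyl]oxiran-2-yl}[2,4,6-tris(triisopropylsilyloxy)phenyl]methanone (racemic) | C=CC(C)(C)c1cc(C2(CO2)C(=O)c3c(O[Si](C(C)C)(C(C)C)C(C)C)cc(O[Si](C(C)C)(C(C)C)C(C)C)cc3O[Si](C(C)C)(C(C)C)C(C)C)c(OC)cc1O[Si](C(C)C)(C(C)C)C(C)C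
F3 | step 7 | (3S)-3,5,7-trihydroxy-3-[4-hydroxy-2-methoxy-5-(2-methylbut-3-en-2-yl)phenyl]-2,3-dihydro-4H-chromen-4-one | C=CC(C)(C)c1cc([C@]2(O)COc3cc(O)cc(O)c3C2=O)c(OC)cc1O
F4 | step 5 | 2-oxo-2-[2,4,6-tris(triisopropylsilyloxy)phenyl]acetaldehyde | O=CC(=O)c1c(O[Si](C(C)C)(C(C)C)C(C)C)cc(O[Si](C(C)C)(C(C)C)C(C)C)cc1O[Si](C(C)C)(C(C)C)C(C)C
F5 | step 5 | [2-methoxy-5-(2-methylbut-3-en-2-yl)-4-(triisopropylsilyloxy)phenyl]lithium | [Li]c1cc(C(C)(C)C=C)c(O[Si](C(C)C)(C(C)C)C(C)C)cc1OC
F6 | step 5 | 2-hydroxy-2-[2-methoxy-5-(2-methylbut-3-en-2-yl)-4-(triisopropylsilyloxy)phenyl]-1-[2,4,6-tris(triisopropylsilyloxy)phenyl]ethanone (racemic) | C=CC(C)(C)c1cc(C(O)C(=O)c2c(O[Si](C(C)C)(C(C)C)C(C)C)cc(O[Si](C(C)C)(C(C)C)C(C)C)cc2O[Si](C(C)C)(C(C)C)C(C)C)c(OC)cc1O[Si](C(C)C)(C(C)C)C(C)C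
F7 | step 5 | 1-[2-methoxy-5-(2-methylbut-3-en-2-yl)-4-(triisopropylsilyloxy)phenyl]-2-oxo-2-[2,4,6-tris(triisopropylsilyloxy)phenyl]ethyl acetate (racemic) | C=CC(C)(C)c1cc(C(OC(C)=O)C(=O)c2c(O[Si](C(C)C)(C(C)C)C(C)C)cc(O[Si](C(C)C)(C(C)C)C(C)C)cc2O[Si](C(C)C)(C(C)C)C(C)C)c(OC)cc1O[Si](C(C)C)(C(C)C)C(C)C
F8 | step 9 | (2R)-2-hydroxy-2-[2-methoxy-5-(2-methylbut-3-en-2-yl)-4-(triisopropylsilyloxy)phenyl]-3-oxo-3-[2,4,6-tris(triisopropylsilyloxy)phenyl]propyl methanesulfonate | C=CC(C)(C)c1cc([C@@](O)(COS(C)(=O)=O)C(=O)c2c(O[Si](C(C)C)(C(C)C)C(C)C)cc(O[Si](C(C)C)(C(C)C)C(C)C)cc2O[Si](C(C)C)(C(C)C)C(C)C)c(OC)cc1O[Si](C(C)C)(C(C)C)C(C)C
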